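C1 is the tertiary carbinol bearing C7H2OBz, then C2 (OBz), C3=C4, C5 (OBz), C6 (OH); O1, O2, O5 and O6 share one face of the single cyclohexene ring and C7 lies on the other.
Feature used: with C7 at the acid level, C7–C1(O)–C2(O)–C3=C4 is an α-oxy-γ,δ-unsaturated acid, the retron of an ester-enolate [3,3] shift. It lies inside the ring, next to C6–O, C5–O and C4, which are C3, C4 and C5 of D-galactose.
Disconnections: O5 benzoate and O1 silyl ether (end game) ⇒ C7 benzoate/alcohol ⇒ acid 13 ⇒ C1–C2 bond, opened back to the silyl ketene acetal of D-galacto-hept-6-enono-1,5-lactone 10, whose (Z)-enol benzoate carries C2 and C3.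
10 ⇒ alkynyl lactone 8 + benzoic acid (the fragile enol ester goes on last) ⇒ diacetone galactose by C6 oxidation and alkynylation. O4 is locked in a 3,4-acetonide before the anomeric oxidation, so only a 1,5-lactone can form.
Ring order: the sugar pyranose ring becomes the δ-lactone (step 5); the carbocycle, the only ring of the target, closes in step 8 in the same event that opens the lactone.

Key step: step 8

Remark: sugar numbering is used for 1–11 and target numbering for 12–18; 5 and 6 are carried on as anomeric mixtures, which is harmless because C1 becomes a carbonyl carbon in step 5.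

Step 1
Reactants: 1 1,2:3,4-di-O-isopropylidene-α-D-galactopyranose
Product: 2 1,2:3,4-di-O-isopropylidene-α-D-galacto-hexodialdo-1,5-pyranose (C6 aldehyde)
Conditions: IBX, EtOAc, 80 °C; filter
Reagents that add atoms: none
Why: IBX oxidation (hypervalent iodine) takes the only free hydroxyl to the aldehyde without over-oxidation, under neutral conditions that neither epimerise C5 nor touch the acetonides, and no stereocentre is created.

Step 2
Reactants: 2 C6 aldehyde; 3 dimethyl (1-diazo-2-oxopropyl)phosphonate
Product: 4 6,7-dideoxy-1,2:3,4-di-O-isopropylidene-α-D-galacto-hept-6-ynopyranose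
Conditions: K2CO3, MeOH, 0 °C → rt
Reagents that add atoms: dimethyl (1-diazo-2-oxopropyl)phosphonate (3), CC(=O)C(=[N+]=[N-])P(=O)(OC)OC
Why: Ohira–Bestmann alkynylation: methoxide deacetylates 3 to the diazomethylphosphonate anion, which olefinates the aldehyde, and loss of N2 with a 1,2-hydrogen shift gives the terminal alkyne, the carbonate base being mild enough to keep the C5 configuration of this aldehyde.

Step 3
Reactants: 4 alkynyl diacetonide
Product: 5 6,7-dideoxy-D-galacto-hept-6-ynopyranose (α/β mixture)
Conditions: TFA–H2O 9:1, 0 °C → rt; co-evaporation with toluene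
Reagents that add atoms: none
Why: Acid-catalysed acetal hydrolysis removes both isopropylidene groups, a terminal alkyne is inert to aqueous trifluoroacetic acid, and C2–C5 are untouched while C1 merely equilibrates.

Step 4
Reactants: 5 free heptynose
Product: 6 6,7-dideoxy-3,4-O-isopropylidene-D-galacto-hept-6-ynopyranose (α/β mixture, 1-OH and 2-OH free)
Conditions: Me2C(OMe)2 (1.2 equiv), TsOH·H2O (cat.), DMF, 0 °C → rt; Et3N quench
Reagents that add atoms: 2,2-dimethoxypropane, COC(C)(C)OC
Why: Kinetically controlled acetonation (transacetalisation with about one equivalent of reagent in DMF) picks the cis-3,4-diol of galacto-configured pyranoses lacking a 6-OH, as known for fucose and arabinose, and tying up O4 excludes furanose forms so that the coming lactone can only be six-membered, any over-acetonated material being 4 itself and reusable.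

Step 5
Reactants: 6 3,4-acetonide lactol
Product: 7 6,7-dideoxy-3,4-O-isopropylidene-D-galacto-hept-6-ynono-1,5-lactone (2-OH free)
Conditions: N-iodosuccinimide (2.5 equiv), Bu4NI (cat.), CH2Cl2, rt, dark; aq. Na2S2O3 wash
Reagents that add atoms: none
Why: Lactol oxidation with N-iodosuccinimide runs through the anomeric hypoiodite, so the hemiacetal C1–H is oxidised well before the secondary 2-OH, the electron-poor terminal alkyne is not iodinated in the absence of AgNO3 or base, and the 1,5-lactone cannot isomerise to a 1,4-lactone because O4 is blocked.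

Step 6
Reactants: 7 hydroxy lactone
Product: 8 2-O-(tert-butyldimethylsilyl)-6,7-dideoxy-3,4-O-isopropylidene-D-galacto-hept-6-ynono-1,5-lactone
Conditions: TBSOTf, 2,6-lutidine, CH2Cl2, −20 → 0 °C
Reagents that add atoms: tert-butyldimethylsilyl trifluoromethanesulfonate, CC(C)(C)[Si](C)(C)OS(=O)(=O)C(F)(F)F
Why: Silyl ether formation with the silyl triflate and a hindered pyridine base caps the deactivated α-hydroxyl without enolising the lactone, and the configuration at C2 is in any case erased in step 8.

Step 7
Reactants: 8 alkynyl lactone; 9 benzoic acid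
Product: 10 7-O-benzoyl-2-O-(tert-butyldimethylsilyl)-6-deoxy-3,4-O-isopropylidene-D-galacto-(Z)-hept-6-enono-1,5-lactone
Conditions: 9 (1.1 equiv), Ru(η3-CH2C(CH3)CH2)2(dppb) (3 mol %; dppb = 1,4-bis(diphenylphosphino)butane), toluene, 60 °C
Reagents that add atoms: benzoic acid (9), O=C(O)c1ccccc1
Why: Ruthenium-catalysed anti-Markovnikov hydroacyloxylation of a terminal alkyne: the alkyne tautomerises to a ruthenium vinylidene whose electrophilic α-carbon is attacked by benzoate, and protonolysis gives net trans addition and hence the (Z)-enol benzoate; propargylic oxygen substituents are tolerated, and the step is placed directly before the rearrangement because an enol ester is an acyl donor and an oxidisable alkene that would be at risk during acetal hydrolysis, next to free hydroxyls, or with halogen oxidants.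

Step 8
Reactants: 10 (Z)-enol benzoate lactone
Product: 13 (1R,2R,5S,6S)-2-benzoyloxy-1-(tert-butyldimethylsilyloxy)-5,6-(isopropylidenedioxy)cyclohex-3-ene-1-carboxylic acid, via silyl ketene acetal 11 (not isolated), via trimethylsilyl ester 12 (not isolated)
Conditions: Me3SiCl–Et3N (excess), then LiN(SiMe3)2 (1.3 equiv) dropwise, THF, −78 → 0 °C; solvent change to toluene, 100 °C (sealed); aq. citric acid, THF, rt
Reagents that add atoms: chlorotrimethylsilane, C[Si](C)(C)Cl (its Me3Si group is carried by 11 and 12 only and is lost again on work-up; 13 holds no atom from a reagent)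
Why: Proposed new method: LiN(SiMe3)2 removes H2 of 10 while Me3SiCl is already present, so the enolate is O-silylated to the ring-fixed ketene acetal 11, which on heating undergoes a concerted suprafacial [3,3] shift in which sugar C2–C7 (target C1–C2) forms as sugar C5–O5 (target C4–O) breaks, giving silyl ester 12 and, after mild hydrolysis, acid 13. The closest known reaction types are the Ireland–Claisen conversion of 6-alkenyl δ-lactones into cyclohex-3-enecarboxylic acids, the thermal Claisen rearrangement of C5-vinyl glycals to carbocycles and the ester-enolate Claisen rearrangement of glycal esters, which already bonds to an oxygen-bearing alkene terminus; new here is an acyloxy group on that terminus, a weak donor that should stabilise rather than penalise a transition state with enolate/allyl-cation character. The cyclohexene ring is closed pericyclically: the two-atom tether C3–C4 links both ends of the six-atom array, so only a boat, bicyclo[2.2.2]octane-like transition state is accessible and the new C3=C4 bond (target numbering) must be cis. Target C1 is controlled by chirality transfer from sugar C5, because the alkenyl group can reach C2 only on the β face that it shares with O3 and O4, which places the silyloxy group on the same side of the new ring as O5 and O6 and the carboxyl group on the opposite side. Target C2 is controlled by the alkene geometry, since in the boat the Z substituent points inward over the tether and ends cis to O1, so the Z purity of 10 becomes the diastereomeric purity of 13. The step needs O-silylation and rearrangement to win over β-elimination of O3, C-silylation and benzoyl transfer, which is secured by the in situ quench at −78 °C, by a hindered non-nucleophilic amide, by the pseudo-equatorial (poorly aligned) C3–O bond of the resting half-chair and by a benzoate that has no α-hydrogen.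

Step 9
Reactants: 13 cyclohexenecarboxylic acid
Product: 14 (1R,2R,5S,6S)-2-benzoyloxy-1-(tert-butyldimethylsilyloxy)-1-(hydroxymethyl)-5,6-(isopropylidenedioxy)cyclohex-3-ene
Conditions: BH3·THF (2 equiv), THF, 0 °C → rt; H2O work-up
Reagents that add atoms: none
Why: Borane reduction of a carboxylic acid proceeds through an acyloxyborane and is faster than attack on benzoate esters or on a 1,2-disubstituted alkene deactivated by two allylic C–O bonds, it tolerates silyl ether and acetonide, and an O2→O7 benzoyl shift would be harmless because both oxygens carry benzoate after step 10.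

Step 10
Reactants: 14 C7 alcohol
Product: 15 [(1R,2R,5S,6S)-2-benzoyloxy-1-(tert-butyldimethylsilyloxy)-5,6-(isopropylidenedioxy)cyclohex-3-en-1-yl]methyl benzoate
Conditions: BzCl, pyridine, DMAP (cat.), CH2Cl2, 0 °C → rt
Reagents that add atoms: benzoyl chloride, O=C(Cl)c1ccccc1
Why: DMAP-catalysed acylation (nucleophilic catalysis) esterifies the neopentyl-type primary alcohol, which is the only free hydroxyl of 14.

Step 11
Reactants: 15 dibenzoate acetonide
Product: 16 [(1S,2R,5S,6S)-2-benzoyloxy-1-(tert-butyldimethylsilyloxy)-5,6-dihydroxycyclohex-3-en-1-yl]methyl benzoate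
Conditions: AcOH–H2O 4:1, 50 °C
Reagents that add atoms: none
Why: Mild acid-catalysed acetal hydrolysis cleaves the dioxolane while the hindered tertiary silyl ether and the benzoates persist, and the silyl group is kept on purpose because it shields O6 in the next step.

Step 12
Reactants: 16 C5,C6-diol
Product: 17 [(1S,2R,5S,6S)-2,5-bis(benzoyloxy)-1-(tert-butyldimethylsilyloxy)-6-hydroxycyclohex-3-en-1-yl]methyl benzoate
Conditions: BzCl (1.05 equiv), pyridine, CH2Cl2, −30 → 0 °C
Reagents that add atoms: benzoyl chloride, O=C(Cl)c1ccccc1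
Why: Sterically controlled selective acylation: the allylic C5–OH has an sp2 CH on one side, whereas C6–OH sits next to the fully substituted C1 with its cis silyloxy group and CH2OBz arm, so one equivalent of benzoyl chloride at low temperature should acylate O5 only.

Step 13
Reactants: 17 silyl-protected tribenzoate
Product: 18 [(1S,2R,5S,6S)-2,5-bis(benzoyloxy)-1,6-dihydroxycyclohex-3-en-1-yl]methyl benzoate (target)
Conditions: aq. HF (48 %), MeCN, 0 °C → rt (plastic vessel)
Reagents that add atoms: none
Why: Fluoride-driven desilylation in acidic medium (formation of the strong Si–F bond) frees the tertiary alcohol without the alkoxide intermediates that would set off benzoate migration between the cis oxygens.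

Compound list
1 | 1,2:3,4-di-O-isopropylidene-α-D-galactopyranose | OC[C@H]1O[C@H](OC(C)(C)O2)[C@H]2[C@@H](OC(C)(C)O3)[C@H]13 | starting material
2 | 1,2:3,4-di-O-isopropylidene-α-D-galacto-hexodialdo-1,5-pyranose | O=C[C@H]1O[C@H](OC(C)(C)O2)[C@H]2[C@@H](OC(C)(C)O3)[C@H]13 | intermediate
3 | dimethyl (1-diazo-2-oxopropyl)phosphonate | CC(=O)C(=[N+]=[N-])P(=O)(OC)OC | starting material
4 | 6,7-dideoxy-1,2:3,4-di-O-isopropylidene-α-D-galacto-hept-6-ynopyranose | C#C[C@H]1O[C@H](OC(C)(C)O2)[C@H]2[C@@H](OC(C)(C)O3)[C@H]13 | intermediate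
5 | 6,7-dideoxy-D-galacto-hept-6-ynopyranose (anomeric mixture) | C#C[C@H]1OC(O)[C@H](O)[C@@H](O)[C@H]1O | intermediate
6 | 6,7-dideoxy-3,4-O-isopropylidene-D-galacto-hept-6-ynopyranose (anomeric mixture) | C#C[C@H]1OC(O)[C@H](O)[C@@H](OC(C)(C)O2)[C@H]12 | intermediate
7 | 6,7-dideoxy-3,4-O-isopropylidene-D-galacto-hept-6-ynono-1,5-lactone | O=C1[C@H](O)[C@@H](OC(C)(C)O2)[C@@H]2[C@H](O1)C#C | intermediate
8 | 2-O-(tert-butyldimethylsilyl)-6,7-dideoxy-3,4-O-isopropylidene-D-galacto-hept-6-ynono-1,5-lactone | O=C1[C@H](O[Si](C)(C)C(C)(C)C)[C@@H](OC(C)(C)O2)[C@@H]2[C@H](O1)C#C | intermediate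
9 | benzoic acid | O=C(O)c1ccccc1 | starting material
10 | 7-O-benzoyl-2-O-(tert-butyldimethylsilyl)-6-deoxy-3,4-O-isopropylidene-D-galacto-(Z)-hept-6-enono-1,5-lactone | O=C1[C@H](O[Si](C)(C)C(C)(C)C)[C@@H](OC(C)(C)O2)[C@@H]2[C@H](O1)/C=C\OC(=O)c1ccccc1 | intermediate
11 | 1-O-trimethylsilyl ketene acetal of 10 (endocyclic C1=C2, other groups unchanged) | C[Si](C)(C)OC1=C(O[Si](C)(C)C(C)(C)C)[C@@H](OC(C)(C)O2)[C@@H]2[C@H](O1)/C=C\OC(=O)c1ccccc1 | intermediate
12 | trimethylsilyl ester of acid 13 | C[Si](C)(C)OC(=O)[C@@]1(O[Si](C)(C)C(C)(C)C)[C@H](OC(=O)c2ccccc2)C=C[C@H](OC(C)(C)O3)[C@@H]13 | intermediate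
13 | (1R,2R,5S,6S)-2-benzoyloxy-1-(tert-butyldimethylsilyloxy)-5,6-(isopropylidenedioxy)cyclohex-3-ene-1-carboxylic acid (four ring oxygens cis, carboxyl trans) | OC(=O)[C@@]1(O[Si](C)(C)C(C)(C)C)[C@H](OC(=O)c2ccccc2)C=C[C@H](OC(C)(C)O3)[C@@H]13 | intermediate
14 | (1R,2R,5S,6S)-2-benzoyloxy-1-(tert-butyldimethylsilyloxy)-1-(hydroxymethyl)-5,6-(isopropylidenedioxy)cyclohex-3-ene | OC[C@@]1(O[Si](C)(C)C(C)(C)C)[C@H](OC(=O)c2ccccc2)C=C[C@H](OC(C)(C)O3)[C@@H]13 | intermediate
15 | [(1R,2R,5S,6S)-2-benzoyloxy-1-(tert-butyldimethylsilyloxy)-5,6-(isopropylidenedioxy)cyclohex-3-en-1-yl]methyl benzoate | O=C(OC[C@@]1(O[Si](C)(C)C(C)(C)C)[C@H](OC(=O)c2ccccc2)C=C[C@H](OC(C)(C)O3)[C@@H]13)c1ccccc1 | intermediate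
16 | [(1S,2R,5S,6S)-2-benzoyloxy-1-(tert-butyldimethylsilyloxy)-5,6-dihydroxycyclohex-3-en-1-yl]methyl benzoate | O=C(OC[C@@]1(O[Si](C)(C)C(C)(C)C)[C@H](OC(=O)c2ccccc2)C=C[C@H](O)[C@@H]1O)c1ccccc1 | intermediate
17 | [(1S,2R,5S,6S)-2,5-bis(benzoyloxy)-1-(tert-butyldimethylsilyloxy)-6-hydroxycyclohex-3-en-1-yl]methyl benzoate | O=C(OC[C@@]1(O[Si](C)(C)C(C)(C)C)[C@H](OC(=O)c2ccccc2)C=C[C@H](OC(=O)c2ccccc2)[C@@H]1O)c1ccccc1 | intermediate
18 | [(1S,2R,5S,6S)-2,5-bis(benzoyloxy)-1,6-dihydroxycyclohex-3-en-1-yl]methyl benzoate | O=C(OC[C@@]1(O)[C@H](OC(=O)c2ccccc2)C=C[C@H](OC(=O)c2ccccc2)[C@@H]1O)c1ccccc1 | target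

Total step count: 13. Longest linear sequence: 13 steps (1 → 18).

Steps most likely to fail

1. Step 8 (labelled step).
- What may go wrong: loss of the C3 oxygen by β-elimination during enolisation; transfer of the benzoyl group to the enolate or to the amide base; or decay of the ketene acetal before the crowded boat transition state is reached.
- Fallback (sets out from 8, returns at 15): the untested enol-ester terminus is given up, the rearrangement is run on the established substrate class, and C2 is oxygenated afterwards by known reactions.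
- Semihydrogenation of 8 (H2, Pd/CaCO3–Pb(OAc)2 Lindlar catalyst, quinoline, EtOAc) should give the vinyl lactone F1.
- LiN(SiMe3)2/Me3SiCl converts it into the silyl ketene acetal F2. In hot toluene this rearranges through the same boat to the trimethylsilyl ester F3, which hydrolyses to the C2-unsubstituted acid F4, with C1 set exactly as in the main route.
- LiAlH4 (THF, 0 °C) reduces it to the primary alcohol F5, and BzCl/pyridine/DMAP gives the C7 benzoate F6.
- Allylic oxidation of the C2 methylene with CrO3·3,5-dimethylpyrazole (CH2Cl2, −20 °C) should lead to the enone F7.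
- Luche reduction (NaBH4, CeCl3·7H2O, MeOH, −78 °C) should deliver hydride anti to the pseudo-axial C1–O bond and give the allylic alcohol F8, with O2 cis to O1. Benzoylation of F8 gives 15.

2. Step 7.
- What may go wrong: sluggish alkyne-to-vinylidene tautomerisation at the branched propargylic centre; leakage to Markovnikov addition or to the E isomer, which would end as the C2 epimer; or ionisation of the propargylic C5–O bond of the lactone.
- Fallback (sets out from 8, returns at 10): the C7–O bond is made by cross-coupling instead of by addition.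
- Rhodium-catalysed trans-hydroboration with pinacolborane ([Rh(cod)Cl]2, P(i-Pr)3, Et3N, cyclohexane, rt) should give the (Z)-alkenylboronate F9.
- KHF2 in aqueous MeOH converts it into the potassium (Z)-alkenyltrifluoroborate F10.
- Copper-catalysed oxidative C–O coupling with benzoic acid 9 (CuBr cat., DMAP, 4 Å molecular sieves, O2, MeCN, 60 °C), a coupling that keeps the alkene geometry, gives 10.

3. Step 9.
- What may go wrong: competing, possibly carboxyl-directed, hydroboration of the ring alkene, or slow hydride transfer within the hindered acyloxyborane.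
- Fallback (sets out from 13, returns at 15): the C2 benzoate is sacrificed and put back.
- LiAlH4 (THF, 0 °C → rt), which does not touch the alkene, reduces the acid and cleaves the ester to the C2,C7-diol F11. Double benzoylation (BzCl, pyridine, DMAP, CH2Cl2) then gives 15 in the same number of operations.

Further compounds
F1 | step 8 | 2-O-(tert-butyldimethylsilyl)-6,7-dideoxy-3,4-O-isopropylidene-D-galacto-hept-6-enono-1,5-lactone | O=C1[C@H](O[Si](C)(C)C(C)(C)C)[C@@H](OC(C)(C)O2)[C@@H]2[C@H](O1)C=C
F2 | step 8 | 1-O-trimethylsilyl ketene acetal of F1 | C[Si](C)(C)OC1=C(O[Si](C)(C)C(C)(C)C)[C@@H](OC(C)(C)O2)[C@@H]2[C@H](O1)C=C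
F3 | step 8 | trimethylsilyl ester of F4 | C[Si](C)(C)OC(=O)[C@@]1(O[Si](C)(C)C(C)(C)C)CC=C[C@H](OC(C)(C)O2)[C@@H]12
F4 | step 8 | (1R,5S,6S)-1-(tert-butyldimethylsilyloxy)-5,6-(isopropylidenedioxy)cyclohex-3-ene-1-carboxylic acid | OC(=O)[C@@]1(O[Si](C)(C)C(C)(C)C)CC=C[C@H](OC(C)(C)O2)[C@@H]12
F5 | step 8 | (1S,5S,6S)-1-(tert-butyldimethylsilyloxy)-1-(hydroxymethyl)-5,6-(isopropylidenedioxy)cyclohex-3-ene | OC[C@@]1(O[Si](C)(C)C(C)(C)C)CC=C[C@H](OC(C)(C)O2)[C@@H]12
F6 | step 8 | [(1S,5S,6S)-1-(tert-butyldimethylsilyloxy)-5,6-(isopropylidenedioxy)cyclohex-3-en-1-yl]methyl benzoate | O=C(OC[C@@]1(O[Si](C)(C)C(C)(C)C)CC=C[C@H](OC(C)(C)O2)[C@@H]12)c1ccccc1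
F7 | step 8 | [(1S,5S,6S)-1-(tert-butyldimethylsilyloxy)-5,6-(isopropylidenedioxy)-2-oxocyclohex-3-en-1-yl]methyl benzoate | O=C(OC[C@@]1(O[Si](C)(C)C(C)(C)C)C(=O)C=C[C@H](OC(C)(C)O2)[C@@H]12)c1ccccc1
F8 | step 8 | [(1R,2R,5S,6S)-1-(tert-butyldimethylsilyloxy)-2-hydroxy-5,6-(isopropylidenedioxy)cyclohex-3-en-1-yl]methyl benzoate | O=C(OC[C@@]1(O[Si](C)(C)C(C)(C)C)[C@H](O)C=C[C@H](OC(C)(C)O2)[C@@H]12)c1ccccc1
F9 | step 7 | 2-O-(tert-butyldimethylsilyl)-6,7-dideoxy-3,4-O-isopropylidene-7-(4,4,5,5-tetramethyl-1,3,2-dioxaborolan-2-yl)-D-galacto-(Z)-hept-6-enono-1,5-lactone | O=C1[C@H](O[Si](C)(C)C(C)(C)C)[C@@H](OC(C)(C)O2)[C@@H]2[C@H](O1)/C=C\B1OC(C)(C)C(C)(C)O1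
F10 | step 7 | potassium (Z)-alkenyltrifluoroborate derived from F9 | O=C1[C@H](O[Si](C)(C)C(C)(C)C)[C@@H](OC(C)(C)O2)[C@@H]2[C@H](O1)/C=C\[B-](F)(F)F.[K+]
F11 | step 9 | (1R,2R,5S,6S)-1-(tert-butyldimethylsilyloxy)-2-hydroxy-1-(hydroxymethyl)-5,6-(isopropylidenedioxy)cyclohex-3-ene | OC[C@@]1(O[Si](C)(C)C(C)(C)C)[C@H](O)C=C[C@H](OC(C)(C)O2)[C@@H]12
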